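the same everywhere: racemization catalyst 0.25 mM

|  | left-handed substrate | right-handed substrate | coupling partner | free catalyst | remark | time |
|---|---|---|---|---|---|---|
| ochre | 0.050 M | 0.050 M | 0.20 M | 0.70 mM | run made earlier |  |
| amber | 0.050 M | 0.050 M | 0.20 M | 1.1 mM | run made earlier |  |
| grey | 0.10 M | 0.10 M | 0.20 M | 0.50 mM | run made earlier |  |
| flask | 0.050 M | 0.050 M | 0.200 M | 0.50 mM |  | 4.0 d |

| run | time / d | left-handed product / % | right-handed product / % |
|---|---|---|---|
| ochre | 0.625 | 44 | 27 |
| ochre | 1.25 | 54 | 31 |
| ochre | 2.08 | 57 | 33 |
| ochre | 3.00 | 59 | 40 |
| ochre | 4.00 | 59 | 42 |
| ochre | 5.00 | 61 | 37 |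
| amber | 0.417 | 45 | 28 |
| amber | 0.625 | 49 | 32 |
| amber | 0.833 | 56 | 32 |
| amber | 1.25 | 54 | 35 |
| amber | 2.08 | 63 | 34 |
| amber | 3.00 | 62 | 41 |
| amber | 5.00 | 62 | 42 |
| grey | 0.417 | 26 | 19 |
| grey | 0.833 | 36 | 24 |
| grey | 1.25 | 38 | 23 |
| grey | 2.50 | 42 | 31 |
| grey | 5.00 | 57 | 33 |

(readings scatter by 2 percentage points)

- left-handed product and right-handed product together, in percent of the left-handed substrate and right-handed substrate charged together, at 4.0 d
- excess of left-handed product over right-handed product in the product at 4.0 d
- whether the exchange between left-handed substrate and right-handed substrate keeps pace with the reaction: how far the product's excess at 4.0 d gets from its value without exchange to its value with instant exchange (above 80 % keeps pace, below 20 % hardly takes part, else lags behind)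

- free catalyst is single-handed; left-handed substrate and right-handed substrate are mirror images of each other, charged as a racemate, each of them at the stated concentration
- an excess is the difference of the two amounts in percent of their sum
- an excess is below zero if the other one leads

**Early readings.** Early on, ochre and amber, both read at 0.625 d, already give you the rate. Call c the fraction of the two substrates reacted, u the fraction left, and m the partner charge as a multiple of the substrate charge, 2.00 in the flask. If the rate follows catalyst, partner and substrate, it integrates to one reaction number (a Damköhler number), N = ln[(m − c)/(m·u)], proportional to catalyst, time and the partner's surplus over substrate.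

**Reading N.** Ochre reads 0.799 and amber 1.14; ochre's, scaled by catalyst, predicts 1.26 for amber. Scaled to the flask, their mean gives 3.49 as the flask's reaction number, and solving for c gives a yield of 98.4 %.

**One number?** N is silent on the excess. Ochre's first reading shows 23.9 %, and amber at 5.00 d, its products summing to 104 %, shows 19.2 %. Equal substrates that never interconvert end in equal products, so I take exchange as keeping pace and the excess as their mean, 21.6 %.

**The forecast.** It says 97 %, 22 % and keeps pace, noting an excess “still about 20% at full conversion in the faster runs”.

**The flask.** It gives 97.8 % and 22.9 %, and exchange keeps pace, 99.0 % of the way.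

    coupling partner + free catalyst + right-handed substrate → free catalyst + right-handed product (k = 1500 /M²/h)
    2 racemization catalyst ⇌ resting dimer, settled at all times (K = 1700 /M)
    coupling partner + free catalyst + left-handed substrate → free catalyst + left-handed product (k = 2400 /M²/h)
    coupling partner ⇌ dormant form (K = 2.00, k = 0.500 /h)
    left-handed substrate + racemization catalyst ⇌ right-handed substrate + racemization catalyst, rate k5*[racemization catalyst]*[left-handed substrate] forward; the back reaction follows from the equilibrium constant (k = 21000 /M/h)

By 0.400 d each substrate in the flask stood at 25.8 % of the two charged together, partner at 24.1 % of its own charge beside 0.103 M of dormant form, and the excess stood at 22.8 %. By 2.00 d the left-handed coupling in the flask had 91 % of its turnover behind it, and at 4.00 d 2.2 % of each substrate's own charge remained, the right-handed leading by an excess of 0.113 %. That yield means N = 3.15 against the reckoned 3.49.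

**Less partner.** With 0.12 M of partner in the same flask, the surplus shrinks, N becomes 0.698 at m = 1.20, and the yield comes to 85.8 %. The computed neighbour gives 83.8 %, with excess 23.0 %.

(The runs were computed with made-up constants.)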